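The plan disconnects C8–C9, the bond between the two adjacent, trans-related CH carbons that the cyclononadiene and the oxolane share. C9 bears the oxolane OCH2 (C10, a reduced carboxyl). C8 bears the quaternary ether carbon C12 (a former alkene carbon). This is the acid/alkenyl 1,2-pattern of an ester-enolate Claisen product. In one operation the silyl ketene acetal of lactone 20 forms C8–C9, contracts the 13-membered ring to the nine-membered carbocycle and sets both fusion centres from C13. Lactone 20 is an allylic macrolactone with the Z-C3=C4 alkene, the C1 methylene, the silylated C5 carbinol, an E-C8=C12 alkene and the prenyl-bearing C13–O centre.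

Key step: step 18

**Remarks before the steps**
* **Atom labels.**
  * C1 is the ring carbon with the exocyclic CH2, and C2 is the ring CH2 next to it.
  * C3=C4 is the Z ring alkene, and C5 is the methyl carbinol carbon.
  * C6 and C7 are ring CH2 groups.
  * C8 (next to C7) and C9 (next to C1) are the fusion CH carbons.
  * C10 is the oxolane OCH2, and C12 is the quaternary ether carbon.
  * C13–C16 is the side chain counted outward from C12, and C17 is the CH2O on C12.
* **Assumption.** The SMILES string defines the target completely: (5S,8S,9R,12R), 3Z, 13E in these labels.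
* **Stereochemical check of 20 and 23 against the target.** (13S) with the E-C8=C12 alkene relays to (8S). The acetal with C1 anti to the ring oxygen (Z by CIP, since OSi outranks OC) gives (9R) through the chair. C5 is untouched.
* **C17–O protection.** It is carried as a pivalate instead of a second silyl ether. The hydride that reduces the acid also removes it, so the C5 TES ether is the only silyl group left and it falls last.
* **C12 stereocentre.** It is set under reagent control, by directed epoxidation and invertive 5-exo opening, because the C8–C12 rotamers give no reliable facial bias.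
* **Linear prenyl group.** It is made by allylation and cross-metathesis, because prenyl metals add through their γ-carbon.
* **Order of alkene introduction.** The isopropylidene alkene is cleaved while it is still the only alkene in the molecule.

Step 1
Reactants: 1 geraniol
Product: 2 (2S,3S)-2,3-epoxygeraniol
Conditions: Ti(OiPr)4 (cat.), L-(+)-DET (cat.), t-BuOOH, 4 Å MS, CH2Cl2, −20 °C
Reagents that add atoms: tert-butyl hydroperoxide, CC(C)(C)OO
Why: Katsuki–Sharpless asymmetric epoxidation touches only the alkene next to the titanium-bound hydroxyl, and L-(+)-tartrate gives the (2S,3S)-epoxide, whose C3 becomes C5 of the target.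

Step 2
Reactants: 2 (2S,3S)-2,3-epoxygeraniol
Product: 3 (2R,3S)-1-chloro-2,3-epoxy-3,7-dimethyloct-6-ene
Conditions: PPh3, CCl4, reflux
Reagents that add atoms: carbon tetrachloride, ClC(Cl)(Cl)Cl
Why: Appel chlorination replaces the primary hydroxyl under neutral conditions and leaves the epoxide carbons unchanged in space (the C2 descriptor changes only because CH2Cl outranks C3).

Step 3
Reactants: 3 (2R,3S)-1-chloro-2,3-epoxy-3,7-dimethyloct-6-ene
Product: 4 (S)-3,7-dimethyloct-6-en-1-yn-3-ol
Conditions: n-BuLi (3.3 equiv), THF, −78 → −20 °C; H2O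
Reagents that add atoms: none
Why: Base-induced eliminative opening of a 2,3-epoxy chloride followed by dehydrochlorination (the epoxy chloride to propargylic alcohol conversion) breaks only the secondary C–O bond, so the tertiary C–O centre is retained as (S).

Step 4
Reactants: 4 (S)-3,7-dimethyloct-6-en-1-yn-3-ol
Product: 5 (S)-triethyl[(3,7-dimethyloct-6-en-1-yn-3-yl)oxy]silane
Conditions: TESOTf, 2,6-lutidine, CH2Cl2, 0 °C
Reagents that add atoms: triethylsilyl triflate, CC[Si](CC)(CC)OS(=O)(=O)C(F)(F)F
Why: Silyl triflate silylation covers the hindered tertiary alcohol, which would otherwise close onto the aldehyde of the next step as a lactol.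

Step 5
Reactants: 5 (S)-triethyl[(3,7-dimethyloct-6-en-1-yn-3-yl)oxy]silane
Product: 6 (S)-4-methyl-4-(triethylsilyloxy)hex-5-ynal
Conditions: O3, CH2Cl2, −78 °C (Sudan III end point); Me2S, −78 °C → rt
Reagents that add atoms: ozone, [O-][O+]=O
Why: Ozonolysis with reductive work-up cleaves the electron-rich trisubstituted alkene far faster than the terminal alkyne, and no other alkene is present at this stage.

Step 6
Reactants: 6 (S)-4-methyl-4-(triethylsilyloxy)hex-5-ynal; 7 dimethyl malonate
Product: 8 dimethyl (S)-2-[4-methyl-4-(triethylsilyloxy)hex-5-yn-1-ylidene]malonate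
Conditions: piperidine (cat.), AcOH (cat.), 4 Å MS, toluene, rt
Reagents that add atoms: none
Why: Knoevenagel condensation installs C12 with both of its oxidised one-carbon arms (C13 and C17) from a symmetrical partner, so no alkene geometry has to be controlled here.

Step 7
Reactants: 8 dimethyl (S)-2-[4-methyl-4-(triethylsilyloxy)hex-5-yn-1-ylidene]malonate
Product: 9 (S)-2-[4-methyl-4-(triethylsilyloxy)hex-5-yn-1-ylidene]propane-1,3-diol
Conditions: DIBAL-H (4.5 equiv), CH2Cl2, −78 → 0 °C; H2O work-up
Reagents that add atoms: none
Why: DIBAL-H in a non-coordinating solvent reduces both ester groups in the 1,2 sense to the 2-alkylidene-1,3-diol, and it leaves the silyl ether and the alkyne alone at these temperatures.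

Step 8
Reactants: 10 4-methyl hydrogen itaconate (4-methoxy-2-methylene-4-oxobutanoic acid)
Product: 11 methyl 3-(hydroxymethyl)but-3-enoate
Conditions: BH3·SMe2 (1.0 equiv), THF, −10 → 0 °C; H2O
Reagents that add atoms: none
Why: Chemoselective borane reduction takes the free conjugated carboxylic acid much faster than the methyl ester, and the electron-poor 1,1-disubstituted alkene is a poor hydroboration partner in the cold.

Step 9
Reactants: 11 methyl 3-(hydroxymethyl)but-3-enoate
Product: 12 methyl 3-(bromomethyl)but-3-enoate
Conditions: CBr4, PPh3, CH2Cl2, 0 °C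
Reagents that add atoms: carbon tetrabromide, BrC(Br)(Br)Br
Why: Appel bromination converts the allylic alcohol under neutral conditions, which avoids lactonisation and migration of the β,γ-double bond.

Step 10
Reactants: 9 (S)-2-[4-methyl-4-(triethylsilyloxy)hex-5-yn-1-ylidene]propane-1,3-diol; 12 methyl 3-(bromomethyl)but-3-enoate
Product: 13 methyl (S)-12-hydroxy-11-(hydroxymethyl)-7-methyl-3-methylene-7-(triethylsilyloxy)dodec-10-en-5-ynoate
Conditions: CuI (cat.), NaI (cat.), K2CO3, DMF, rt
Reagents that add atoms: none
Why: Copper(I)-catalysed allylation of a terminal alkyne forms C2–C3, tolerates free hydroxyls and needs only carbonate as base, and direct and allyl-shifted attack on 12 give the same product.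

Step 11
Reactants: 13 methyl (S)-12-hydroxy-11-(hydroxymethyl)-7-methyl-3-methylene-7-(triethylsilyloxy)dodec-10-en-5-ynoate
Product: 14 methyl (5Z,7S)-12-hydroxy-11-(hydroxymethyl)-7-methyl-3-methylene-7-(triethylsilyloxy)dodeca-5,10-dienoate
Conditions: H2 (1 atm), Lindlar catalyst, quinoline, EtOAc, rt
Reagents that add atoms: none
Why: Lindlar semihydrogenation adds hydrogen syn to the only alkyne and gives the Z-C3=C4 alkene, while the more weakly bound 1,1-di- and trisubstituted alkenes stay intact.

Step 12
Reactants: 14 methyl (5Z,7S)-12-hydroxy-11-(hydroxymethyl)-7-methyl-3-methylene-7-(triethylsilyloxy)dodeca-5,10-dienoate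
Product: 15 methyl (5Z,7S,10E)-11-formyl-12-hydroxy-7-methyl-3-methylene-7-(triethylsilyloxy)dodeca-5,10-dienoate
Conditions: TEMPO (cat.), PhI(OAc)2 (1.0 equiv), CH2Cl2, 0 °C
Reagents that add atoms: none
Why: Oxoammonium (TEMPO) oxidation with one equivalent of oxidant takes the less hindered CH2OH anti to the chain and then slows on the deactivated enal, and the resulting E-enal (CHO anti to C7) is also the thermodynamic isomer.

Step 13
Reactants: 15 methyl (5Z,7S,10E)-11-formyl-12-hydroxy-7-methyl-3-methylene-7-(triethylsilyloxy)dodeca-5,10-dienoate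
Product: 16 methyl (5Z,7S,10E)-11-formyl-7-methyl-3-methylene-12-(pivaloyloxy)-7-(triethylsilyloxy)dodeca-5,10-dienoate
Conditions: PivCl, pyridine, CH2Cl2, 0 °C
Reagents that add atoms: pivaloyl chloride, CC(C)(C)C(=O)Cl
Why: Acylation of the remaining primary alcohol gives an ester without α-hydrogens that survives amide bases, and the weakly nucleophilic pyridine avoids addition–elimination on the acyloxymethyl enal.

Step 14
Reactants: 16 methyl (5Z,7S,10E)-11-formyl-7-methyl-3-methylene-12-(pivaloyloxy)-7-(triethylsilyloxy)dodeca-5,10-dienoate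
Product: 17 methyl (5Z,7S,10E,12S)-12-hydroxy-7-methyl-3-methylene-11-(pivaloyloxymethyl)-7-(triethylsilyloxy)pentadeca-5,10,14-trienoate
Conditions: (−)-Ipc2B(allyl) (commercial solution), Et2O, −78 °C; ethanolamine, rt
Reagents that add atoms: (−)-B-allyldiisopinocampheylborane, C=CCB([C@@H]1C[C@@H]2C[C@H]([C@H]1C)C2(C)C)[C@@H]1C[C@@H]2C[C@H]([C@H]1C)C2(C)C
Why: Brown asymmetric allylboration adds 1,2 to the enal through a closed chair, ignores both esters, and with the (−)-reagent attacks the Si face to set the C13 carbinol as (S).

Step 15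
Reactants: 17 methyl (5Z,7S,10E,12S)-12-hydroxy-7-methyl-3-methylene-11-(pivaloyloxymethyl)-7-(triethylsilyloxy)pentadeca-5,10,14-trienoate
Product: 18 methyl (5Z,7S,10E,12S)-12-hydroxy-7,15-dimethyl-3-methylene-11-(pivaloyloxymethyl)-7-(triethylsilyloxy)hexadeca-5,10,14-trienoate
Conditions: Grubbs II (cat.), 2-methylbut-2-ene/CH2Cl2, 35 °C
Reagents that add atoms: 2-methylbut-2-ene, CC=C(C)C
Why: Olefin cross-metathesis in excess 2-methylbut-2-ene turns the only monosubstituted alkene into the linear prenyl group, while the 1,1-disubstituted, trisubstituted and quaternary-flanked Z alkenes are much slower partners.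

Step 16
Reactants: 18 methyl (5Z,7S,10E,12S)-12-hydroxy-7,15-dimethyl-3-methylene-11-(pivaloyloxymethyl)-7-(triethylsilyloxy)hexadeca-5,10,14-trienoate
Product: 19 (5Z,7S,10E,12S)-12-hydroxy-7,15-dimethyl-3-methylene-11-(pivaloyloxymethyl)-7-(triethylsilyloxy)hexadeca-5,10,14-trienoic acid (seco acid)
Conditions: Me3SnOH, 1,2-DCE, 70 °C; dil. HCl wash
Reagents that add atoms: trimethyltin hydroxide, C[Sn](C)(C)O
Why: Trimethyltin hydroxide ester cleavage is nearly neutral, so the methyl ester falls without loss of the pivalate and without shifting the β,γ-double bond into conjugation.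

Step 17
Reactants: 19 seco acid
Product: 20 13-membered allylic lactone O–C10(=O)–C9H2–C1(=CH2)–C2H2–C3H=C4H(Z)–C5(CH3)(OTES)(S)–C6H2–C7H2–C8H=C12(CH2OPiv)(E)–C13H(prenyl)(S)–O
Conditions: MNBA, DMAP, CH2Cl2, rt, slow addition at high dilution
Reagents that add atoms: none
Why: Shiina macrolactonisation activates the acid at room temperature and closes the ring on the only free hydroxyl with retention at C13, the 13-membered ring being large enough to hold one E and one Z alkene.

Step 18
Reactants: 20 13-membered allylic lactone
Product: 23 (5S,8S,9R)-cyclononadiene carboxylic acid with CO2H on C9 trans to the C12=C13 alkenyl group on C8, via silyl ketene acetal 21 (not isolated), via silyl ester 22 (not isolated)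
Conditions: LDA, THF–DMPU (4:1), −78 °C; TBSCl, −78 °C → rt; toluene, 80 °C; THF–H2O–AcOH, rt
Reagents that add atoms: none
Why: LDA in THF–DMPU removes a C9 proton (activated by the carbonyl and by the C1 methylene) and TBSCl traps the enolate on oxygen as ketene acetal 21, in which C1 is syn to OSi and anti to the ring oxygen; warming then drives a concerted suprafacial [3,3] shift that joins C9 to C8 while C13–O breaks and C12=C13 forms, and mild hydrolysis of silyl ester 22 frees the acid. The closest known reaction type is the Ireland–Claisen rearrangement run as a four-atom ring contraction of macrocyclic allylic lactones, and O-silyl dienolates of 3-methylbutenoate esters are known to rearrange through their α-carbon. The nine-membered carbocycle closes transannularly: all six reacting atoms sit in the 13-membered ring, the C1–C7 tether bridges the two bonding termini, and O, C10, C13 and C12 are pushed out of the ring. C8 is set by the C13 carbinol centre, because in the chair with the prenyl group equatorial the new bond forms on the alkene face from which the oxygen departs, which also places C14 anti to C8 on the new alkene. C9 is set by pairing the E-C8=C12 alkene with the C1-anti-to-oxygen acetal in that chair, so that both tether ends are equatorial and CO2H and the alkenyl group end up trans. The step needs O- over C-silylation, retention of acetal geometry and chair over boat, which the polar co-solvent, the bulky silyl chloride and the diequatorial seven-atom tether are meant to secure, whereas regiochemistry is inherent since only C9 of the dienolate lies six atoms from C8.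

Step 19
Reactants: 23 (5S,8S,9R)-cyclononadiene carboxylic acid
Product: 24 (5S,8S,9R)-diol with C9–CH2OH (C10) and the allylic C17–OH on the C12=C13 alkene
Conditions: LiAlH4, Et2O, 0 °C → rt; H2O work-up
Reagents that add atoms: none
Why: Lithium aluminium hydride reduces the carboxylate to the C10 alcohol and cleaves the pivalate in the same operation, the carboxylate salt protects C9 from epimerisation, and the TES ether and the isolated alkenes are inert.

Step 20
Reactants: 24 (5S,8S,9R)-diol
Product: 26 oxolane diol (5S,8S,9R,12R,13R) with C17–OH on C12 plus a secondary C13–OH, via epoxy diol 25 (not isolated)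
Conditions: Ti(OiPr)4 (cat.), L-(+)-DIPT (cat.), t-BuOOH, 4 Å MS, CH2Cl2, −20 °C; then PPTS (cat.), CH2Cl2, 0 °C
Reagents that add atoms: tert-butyl hydroperoxide, CC(C)(C)OO
Why: Katsuki–Sharpless epoxidation is confined to the only allylic alcohol and L-(+)-tartrate gives the (12S,13R)-epoxide, as in the 2S series it forms from Z-3-substituted allylic alcohols, after which acid-catalysed 5-exo-tet opening by C10–OH at the tertiary C12 with inversion sets (12R) and closes the oxolane.

Step 21
Reactants: 26 oxolane diol; 27 nonadecanoic acid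
Product: 28 C17 nonadecanoate of 26 with the C13–OH free
Conditions: EDC, DMAP (cat.), CH2Cl2, 0 °C
Reagents that add atoms: none
Why: Carbodiimide/DMAP (Steglich-type) esterification with one equivalent of acid takes the primary C17–OH in preference to the secondary C13–OH, which is flanked by the quaternary C12.

Step 22
Reactants: 28 C17 nonadecanoate of 26
Product: 30 C5-O-triethylsilyl ether of the target, via mesylate 29 (not isolated)
Conditions: MsCl, Et3N, CH2Cl2, −10 °C; then DBU, toluene, 80 °C
Reagents that add atoms: none
Why: Sulfonylation followed by E2 elimination can only remove an allylic C14 hydrogen because C12 is quaternary, the anti-periplanar arrangement with C15 away from C12 gives the conjugated 13E-diene, and the auxiliary C13 centre disappears as planned.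

Step 23
Reactants: 30 C5-O-triethylsilyl ether of the target
Product: 31 CNP0120482.1 (5S,8S,9R,12R; 3Z,13E)
Conditions: TBAF, AcOH (1:1), THF, 0 °C → rt
Reagents that add atoms: none
Why: Buffered fluoride desilylation removes the only silyl group without acid, which spares the ionisable dienyl tertiary ether and the tertiary allylic alcohol, and without free base, which spares the ester.

**Compound list**
1 | geraniol | CC(C)=CCC/C(C)=C/CO | starting material
2 | (2S,3S)-2,3-epoxygeraniol | CC(C)=CCC[C@]1([C@@H](O1)CO)C | intermediate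
3 | (2R,3S)-1-chloro-2,3-epoxy-3,7-dimethyloct-6-ene | CC(C)=CCC[C@]1([C@@H](O1)CCl)C | intermediate
4 | (S)-3,7-dimethyloct-6-en-1-yn-3-ol | C#C[C@@](C)(O)CCC=C(C)C | intermediate
5 | TES ether of 4 | C#C[C@@](C)(O[Si](CC)(CC)CC)CCC=C(C)C | intermediate
6 | (S)-4-methyl-4-(triethylsilyloxy)hex-5-ynal | C#C[C@@](C)(O[Si](CC)(CC)CC)CCC=O | intermediate
7 | dimethyl malonate | COC(=O)CC(=O)OC | starting material
8 | alkylidene malonate | C#C[C@@](C)(O[Si](CC)(CC)CC)CCC=C(C(=O)OC)C(=O)OC | intermediate
9 | 2-alkylidene-1,3-diol | C#C[C@@](C)(O[Si](CC)(CC)CC)CCC=C(CO)CO | intermediate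
10 | 4-methyl hydrogen itaconate | C=C(CC(=O)OC)C(=O)O | starting material
11 | methyl 3-(hydroxymethyl)but-3-enoate | C=C(CO)CC(=O)OC | intermediate
12 | methyl 3-(bromomethyl)but-3-enoate | C=C(CBr)CC(=O)OC | intermediate
13 | skipped enyne diol ester | COC(=O)CC(=C)CC#C[C@@](C)(O[Si](CC)(CC)CC)CCC=C(CO)CO | intermediate
14 | Z-skipped diene diol ester | COC(=O)CC(=C)C/C=C\[C@@](C)(O[Si](CC)(CC)CC)CCC=C(CO)CO | intermediate
15 | E-hydroxymethyl enal | COC(=O)CC(=C)C/C=C\[C@@](C)(O[Si](CC)(CC)CC)CC/C=C(\CO)C=O | intermediate
16 | E-pivaloyloxymethyl enal | COC(=O)CC(=C)C/C=C\[C@@](C)(O[Si](CC)(CC)CC)CC/C=C(\COC(=O)C(C)(C)C)C=O | intermediate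
17 | (13S)-allyl carbinol | COC(=O)CC(=C)C/C=C\[C@@](C)(O[Si](CC)(CC)CC)CC/C=C(\COC(=O)C(C)(C)C)[C@H](CC=C)O | intermediate
18 | (13S)-prenyl carbinol | COC(=O)CC(=C)C/C=C\[C@@](C)(O[Si](CC)(CC)CC)CC/C=C(\COC(=O)C(C)(C)C)[C@H](CC=C(C)C)O | intermediate
19 | seco acid | OC(=O)CC(=C)C/C=C\[C@@](C)(O[Si](CC)(CC)CC)CC/C=C(\COC(=O)C(C)(C)C)[C@H](CC=C(C)C)O | intermediate
20 | 13-membered allylic lactone (5S,13S; 3Z,8E) | O=C1CC(=C)C/C=C\[C@@](C)(O[Si](CC)(CC)CC)CC/C=C(\COC(=O)C(C)(C)C)[C@H](CC=C(C)C)O1 | intermediate
21 | (Z)-O-TBS ketene acetal of 20 (C1 anti to ring O) | CC(C)(C)[Si](C)(C)O/C1=C\C(=C)C/C=C\[C@@](C)(O[Si](CC)(CC)CC)CC/C=C(\COC(=O)C(C)(C)C)[C@H](CC=C(C)C)O1 | intermediate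
22 | TBS ester of 23 | C=C1C/C=C\[C@@](C)(O[Si](CC)(CC)CC)CC[C@H](/C(COC(=O)C(C)(C)C)=C/CC=C(C)C)[C@H]1C(=O)O[Si](C)(C)C(C)(C)C | intermediate
23 | (5S,8S,9R)-cyclononadiene carboxylic acid | C=C1C/C=C\[C@@](C)(O[Si](CC)(CC)CC)CC[C@H](/C(COC(=O)C(C)(C)C)=C/CC=C(C)C)[C@H]1C(=O)O | intermediate
24 | (5S,8S,9R)-diol | C=C1C/C=C\[C@@](C)(O[Si](CC)(CC)CC)CC[C@H](/C(CO)=C/CC=C(C)C)[C@H]1CO | intermediate
25 | (12S,13R)-epoxy diol | C=C1C/C=C\[C@@](C)(O[Si](CC)(CC)CC)CC[C@H]([C@@]2(CO)O[C@@H]2CC=C(C)C)[C@H]1CO | intermediate
26 | oxolane diol (5S,8S,9R,12R,13R) | C=C1C/C=C\[C@@](C)(O[Si](CC)(CC)CC)CC[C@H]2[C@H]1CO[C@@]2([C@H](O)CC=C(C)C)CO | intermediate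
27 | nonadecanoic acid | CCCCCCCCCCCCCCCCCCC(=O)O | starting material
28 | C17 nonadecanoate, C13–OH free | C=C1C/C=C\[C@@](C)(O[Si](CC)(CC)CC)CC[C@H]2[C@H]1CO[C@@]2([C@H](O)CC=C(C)C)COC(=O)CCCCCCCCCCCCCCCCCC | intermediate
29 | C13 mesylate of 28 | C=C1C/C=C\[C@@](C)(O[Si](CC)(CC)CC)CC[C@H]2[C@H]1CO[C@@]2([C@H](OS(C)(=O)=O)CC=C(C)C)COC(=O)CCCCCCCCCCCCCCCCCC | intermediate
30 | C5-O-TES ether of the target | C=C1C/C=C\[C@@](C)(O[Si](CC)(CC)CC)CC[C@H]2[C@H]1CO[C@@]2(/C=C/C=C(C)C)COC(=O)CCCCCCCCCCCCCCCCCC | intermediate
31 | CNP0120482.1 | C=C1C/C=C\[C@@](C)(O)CC[C@H]2[C@H]1CO[C@@]2(/C=C/C=C(C)C)COC(=O)CCCCCCCCCCCCCCCCCC | target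

**Total step count:** 23
**Longest linear sequence:** 21 steps (steps 1–7 and 10–23, from geraniol)

**The three steps most likely to fail**

**Step 18.** The dienolate may equilibrate before it is trapped, or it may be silylated on carbon. The medium-ring transition state may also turn boat-like, or it may demand temperatures at which the acetal decays. Each of these erodes conversion or the trans relation. The fallback replaces hard enolisation, silyl trapping and heating by soft enolisation to a boron enolate.
* It sets out from 20. Bu2BOTf and i-Pr2NEt in CH2Cl2 at −78 °C should give the dibutylboron ketene acetal F1. Its geometry (C1 syn to OB) is fixed by deprotonation of the boron-bound ester and does not depend on the solvent.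
* Boron ester enolates undergo the [3,3] shift between −20 °C and room temperature, and this is also known for contractions of macrolactones. The shift should give the dibutylboryl ester F2.
* Aqueous work-up comes back to the route at 23.

**Step 20.** Epoxidation of a hindered, Z-substituted and 2-branched allylic alcohol may be slow, or it may be mismatched with the C8 centre. The opening may also drift to the 6-endo mode or lose its invertive character at the tertiary carbon. The fallback activates the alkene with palladium(II) and forms the diene in the same event.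
* It sets out from 23. i-BuOCOCl and N-methylmorpholine give the mixed carbonic anhydride F3, which NaBH4 reduces to the C10 alcohol with retained pivalate F4.
* Pd(TFA)2 (cat.), pyridine, Na2CO3, 3 Å MS, O2, toluene, 80 °C should bring about Wacker-type 5-exo oxypalladation at C12 and β-hydride loss toward C14. This gives the oxolane dienyl pivalate F5. The facial sense then rests on the substrate, and the C12 epimers would have to be separated.
* DIBAL-H frees the oxolane dienyl alcohol F6.
* Carbodiimide esterification with 27 comes back to the route at 30, so steps 19–22 are bypassed.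

**Step 17.** Activation of the β,γ-unsaturated acyl group in the presence of DMAP may move the C1 double bond into conjugation, and oligomerisation may compete with ring closure. The fallback activates the alcohol in place of the acid.
* It sets out from 16. (+)-Ipc2B(allyl) gives the (13R)-allyl carbinol F7.
* Cross-metathesis as in step 15 gives the (13R)-prenyl carbinol F8, and Me3SnOH gives the (13R)-seco acid F9.
* Mitsunobu macrolactonisation (PPh3, DIAD, toluene, high dilution) lets the unactivated carboxylate displace the activated C13 oxygen with inversion. It comes back to the route at 20.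

**Further compounds**
F1 | step 18 | dibutylboron ketene acetal of 20 | CCCCB(CCCC)O/C1=C\C(=C)C/C=C\[C@@](C)(O[Si](CC)(CC)CC)CC/C=C(\COC(=O)C(C)(C)C)[C@H](CC=C(C)C)O1
F2 | step 18 | dibutylboryl ester of 23 | C=C1C/C=C\[C@@](C)(O[Si](CC)(CC)CC)CC[C@H](/C(COC(=O)C(C)(C)C)=C/CC=C(C)C)[C@H]1C(=O)OB(CCCC)CCCC
F3 | step 20 | mixed isobutyl carbonic anhydride of 23 | C=C1C/C=C\[C@@](C)(O[Si](CC)(CC)CC)CC[C@H](/C(COC(=O)C(C)(C)C)=C/CC=C(C)C)[C@H]1C(=O)OC(=O)OCC(C)C
F4 | step 20 | C10 alcohol with retained pivalate | C=C1C/C=C\[C@@](C)(O[Si](CC)(CC)CC)CC[C@H](/C(COC(=O)C(C)(C)C)=C/CC=C(C)C)[C@H]1CO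
F5 | step 20 | oxolane dienyl pivalate | C=C1C/C=C\[C@@](C)(O[Si](CC)(CC)CC)CC[C@H]2[C@H]1CO[C@@]2(/C=C/C=C(C)C)COC(=O)C(C)(C)C
F6 | step 20 | oxolane dienyl alcohol | C=C1C/C=C\[C@@](C)(O[Si](CC)(CC)CC)CC[C@H]2[C@H]1CO[C@@]2(/C=C/C=C(C)C)CO
F7 | step 17 | (13R)-allyl carbinol | COC(=O)CC(=C)C/C=C\[C@@](C)(O[Si](CC)(CC)CC)CC/C=C(\COC(=O)C(C)(C)C)[C@@H](CC=C)O
F8 | step 17 | (13R)-prenyl carbinol | COC(=O)CC(=C)C/C=C\[C@@](C)(O[Si](CC)(CC)CC)CC/C=C(\COC(=O)C(C)(C)C)[C@@H](CC=C(C)C)O
F9 | step 17 | (13R)-seco acid | OC(=O)CC(=C)C/C=C\[C@@](C)(O[Si](CC)(CC)CC)CC/C=C(\COC(=O)C(C)(C)C)[C@@H](CC=C(C)C)O
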